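**Retrosynthetic overview**
- Target ⇐ diimide reduction of a side-chain C9=C10 alkene left by the Wittig reaction that attaches the phenyloctyl tail.
- The 1,2-dioxane (the only ring, closed in the penultimate step): C6–O bond by a chiral-acid-catalysed 6-exo cyclisation of a C3 hydroperoxide onto a C6 1,1-disubstituted alkene; this sets C6.
- C3–O bond: amine-catalysed enantioselective peroxy-Michael addition of a ketal hydroperoxide to an (E)-enal (sets C3), then CHO → CO2H.
- C8 and C4: two organocatalytic α-allylations of propanal on a 2-methylidenepropane-1,3-diyl bis-silane linchpin; C1–C2 by a formyl Wittig reaction.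

Assumption: the SMILES is read as (3S,4S,6R,8R), and (8-bromooctyl)benzene, the bis-silane linchpin, the formyl ylide and both antipodes of the catalysts are taken as purchasable (the bis-silane is otherwise one step from 3-chloro-2-(chloromethyl)prop-1-ene, Mg and Me3SiCl).

**Route**

Step 1
Reactants: 1 (8-bromooctyl)benzene
Product: 2 triphenyl(8-phenyloctyl)phosphonium bromide
Conditions: PPh3, MeCN, reflux, 36 h
Reagents that add atoms: triphenylphosphine, c1ccc(cc1)P(c1ccccc1)c1ccccc1
Why: SN2 quaternisation of PPh3 by an unhindered primary bromide (phosphonium salt formation).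

Step 2
Reactants: 3 propanal; 4 trimethyl{2-[(trimethylsilyl)methyl]prop-2-en-1-yl}silane (2.5 equiv)
Product: 5 (2S)-2-methyl-4-[(trimethylsilyl)methyl]pent-4-enal
Conditions: (2R,5R)-5-benzyl-2-tert-butyl-3-methylimidazolidin-4-one·TFA (20 mol %), CAN (2 equiv), NaHCO3, H2O, DME, −20 °C
Reagents that add atoms: none
Why: Organo-SOMO α-allylation, in which CAN oxidises the catalyst enamine to a radical cation that adds to the excess bis-silane and loses Me3Si+ to leave a new allylsilane; the (2R,5R) catalyst exposes the Re face of the E radical cation, giving the (S) centre (future C8).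

Step 3
Reactants: 5 (2S)-2-methyl-4-[(trimethylsilyl)methyl]pent-4-enal; 2 triphenyl(8-phenyloctyl)phosphonium bromide
Product: 7 trimethyl[(4S,5Z)-4-methyl-2-methylidene-13-phenyltridec-5-en-1-yl]silane, via phosphorus ylide 6 (not isolated)
Conditions: NaHMDS, THF, −78 °C; then 5, −78 → 0 °C
Reagents that add atoms: none
Why: Salt-free Wittig olefination of a non-stabilised ylide (Z-selective), run cold to protect the α-stereocentre; the alkene geometry is irrelevant because it is reduced in step 10.

Step 4
Reactants: 7 trimethyl[(4S,5Z)-4-methyl-2-methylidene-13-phenyltridec-5-en-1-yl]silane; 3 propanal (3 equiv)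
Product: 8 (2S,6S,7Z)-2,6-dimethyl-4-methylidene-15-phenylpentadec-7-enal
Conditions: (2R,5R)-5-benzyl-2-tert-butyl-3-methylimidazolidin-4-one·TFA (20 mol %), CAN (portionwise), NaHCO3, H2O, DME, −20 °C
Reagents that add atoms: none
Why: Second organo-SOMO α-allylation, in which the propanal radical cation adds to the nucleophilic allylsilane rather than the Z-alkene and desilylation creates the C6 exo-methylene; the same catalyst antipode sets the (S) centre (future C4) under catalyst control, the remote centre having no influence.

Step 5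
Reactants: 8 (2S,6S,7Z)-2,6-dimethyl-4-methylidene-15-phenylpentadec-7-enal; 9 (triphenyl-λ5-phosphanylidene)acetaldehyde
Product: 10 (2E,4S,8S,9Z)-4,8-dimethyl-6-methylidene-17-phenylheptadeca-2,9-dienal
Conditions: 9 (1.2 equiv), toluene, 80 °C
Reagents that add atoms: none
Why: Wittig olefination with a stabilised formyl ylide gives the (E)-enal under neutral conditions that do not epimerise C4.

Step 6
Reactants: 11 2,3-dimethylbut-2-ene
Product: 13 2-methoxypropan-2-yl hydroperoxide, via acetone O-oxide 12 (not isolated)
Conditions: O3, MeOH/CH2Cl2, −78 °C; N2 purge, cold concentration, used as a solution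
Reagents that add atoms: ozone, [O-][O+]=O; methanol, CO
Why: Ozonolysis with methanol trapping of the Criegee carbonyl oxide gives the monoperoxyketal hydroperoxide.

Step 7
Reactants: 10 (2E,4S,8S,9Z)-4,8-dimethyl-6-methylidene-17-phenylheptadeca-2,9-dienal; 13 2-methoxypropan-2-yl hydroperoxide (1.5 equiv)
Product: 14 (3S,4S,8S,9Z)-3-[(2-methoxypropan-2-yl)peroxy]-4,8-dimethyl-6-methylidene-17-phenylheptadec-9-enal
Conditions: (S)-2-{bis[3,5-bis(trifluoromethyl)phenyl](trimethylsilyloxy)methyl}pyrrolidine (10 mol %), toluene, 0 °C
Reagents that add atoms: none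
Why: Iminium-catalysed enantioselective peroxy-Michael addition to an enal, in which the hydroperoxide adds to the E-iminium anti to the CAr2OSiMe3 group to give 3S; this face is also the one favoured by the 4S centre (attack anti to the C5 chain in the A(1,3)-minimised conformer), so the pair should be matched.

Step 8
Reactants: 14 (3S,4S,8S,9Z)-3-[(2-methoxypropan-2-yl)peroxy]-4,8-dimethyl-6-methylidene-17-phenylheptadec-9-enal
Product: 16 (3S,4S,8S,9Z)-3-hydroperoxy-4,8-dimethyl-6-methylidene-17-phenylheptadec-9-enoic acid, via peroxyketal acid 15 (not isolated)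
Conditions: NaClO2, NaH2PO4, 2-methylbut-2-ene, t-BuOH/H2O, 0 °C; then AcOH/THF/H2O, rt
Reagents that add atoms: sodium chlorite, [Na+].[O-]Cl=O
Why: Pinnick oxidation (HOCl scavenged, so alkenes and O–O survive) removes the retro-Michael-prone aldehyde at once, and mild aqueous acid then hydrolyses the monoperoxyketal to the free hydroperoxide without touching C3.

Step 9
Reactants: 16 (3S,4S,8S,9Z)-3-hydroperoxy-4,8-dimethyl-6-methylidene-17-phenylheptadec-9-enoic acid
Product: 17 2-[(3S,4S,6R)-4,6-dimethyl-6-[(2S,3Z)-2-methyl-11-phenylundec-3-en-1-yl]-1,2-dioxan-3-yl]acetic acid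
Conditions: confined chiral imidodiphosphorimidate (IDPi) Brønsted acid (N-triflyl core, 3,3′-diaryl-BINOL walls; antipode that gives 6R, 5–10 mol %), CHCl3/cyclohexane, 5 Å MS, rt → 35 °C, dark
Reagents that add atoms: none
Why: Proposed new method: the confined strong acid protonates the 1,1-disubstituted alkene to a tertiary C6 cation held as a contact ion pair in the chiral anion pocket, and the terminal oxygen of the C3 hydroperoxide (an α-effect nucleophile too weakly basic to quench the acid) closes the ring by 6-exo attack through a chair with 4-Me equatorial, the pocket selecting the face that puts the CH2R arm equatorial and the new methyl axial (6R) where the substrate's own bias is small; the closest known reactions are IDPi-catalysed asymmetric intramolecular hydroalkoxylation of unactivated 1,1-disubstituted alkenes with alcohols and the classical strong-acid addition of hydroperoxides to isobutene-type alkenes, neither shown for an enantioselective hydroperoxide cyclisation.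

Step 10
Reactants: 17 2-[(3S,4S,6R)-4,6-dimethyl-6-[(2S,3Z)-2-methyl-11-phenylundec-3-en-1-yl]-1,2-dioxan-3-yl]acetic acid
Product: 18 2-[(3S,4S,6R)-4,6-dimethyl-6-[(2R)-2-methyl-11-phenylundecyl]-1,2-dioxan-3-yl]acetic acid
Conditions: dipotassium azodicarboxylate, AcOH, pyridine, MeOH/CH2Cl2, 0 °C → rt
Reagents that add atoms: none
Why: Diimide transfer hydrogenation saturates the disubstituted C=C by concerted syn H2 delivery and leaves the O–O bond, the acid and all four stereocentres untouched (the C8 descriptor changes from S to R only through CIP priorities).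

**Compound list**
1 | (8-bromooctyl)benzene | BrCCCCCCCCc1ccccc1 | starting material
2 | triphenyl(8-phenyloctyl)phosphonium bromide | [Br-].c1ccc(cc1)CCCCCCCC[P+](c1ccccc1)(c1ccccc1)c1ccccc1 | intermediate
3 | propanal | CCC=O | starting material
4 | trimethyl{2-[(trimethylsilyl)methyl]prop-2-en-1-yl}silane | C[Si](C)(C)CC(=C)C[Si](C)(C)C | starting material
5 | (2S)-2-methyl-4-[(trimethylsilyl)methyl]pent-4-enal | C[Si](C)(C)CC(=C)C[C@H](C)C=O | intermediate
6 | triphenyl(8-phenyloctylidene)-λ5-phosphane (ylide) | c1ccc(cc1)CCCCCCCC=P(c1ccccc1)(c1ccccc1)c1ccccc1 | intermediate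
7 | trimethyl[(4S,5Z)-4-methyl-2-methylidene-13-phenyltridec-5-en-1-yl]silane | C[Si](C)(C)CC(=C)C[C@H](C)/C=C\CCCCCCCc1ccccc1 | intermediate
8 | (2S,6S,7Z)-2,6-dimethyl-4-methylidene-15-phenylpentadec-7-enal | C=C(C[C@H](C)C=O)C[C@H](C)/C=C\CCCCCCCc1ccccc1 | intermediate
9 | (triphenyl-λ5-phosphanylidene)acetaldehyde | O=CC=P(c1ccccc1)(c1ccccc1)c1ccccc1 | starting material
10 | (2E,4S,8S,9Z)-4,8-dimethyl-6-methylidene-17-phenylheptadeca-2,9-dienal | C=C(C[C@H](C)/C=C/C=O)C[C@H](C)/C=C\CCCCCCCc1ccccc1 | intermediate
11 | 2,3-dimethylbut-2-ene | CC(C)=C(C)C | starting material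
12 | acetone O-oxide (Criegee intermediate) | CC(C)=[O+][O-] | intermediate
13 | 2-methoxypropan-2-yl hydroperoxide | COC(C)(C)OO | intermediate
14 | (3S,4S,8S,9Z)-3-[(2-methoxypropan-2-yl)peroxy]-4,8-dimethyl-6-methylidene-17-phenylheptadec-9-enal | C=C(C[C@H](C)[C@H](CC=O)OOC(C)(C)OC)C[C@H](C)/C=C\CCCCCCCc1ccccc1 | intermediate
15 | (3S,4S,8S,9Z)-3-[(2-methoxypropan-2-yl)peroxy]-4,8-dimethyl-6-methylidene-17-phenylheptadec-9-enoic acid | C=C(C[C@H](C)[C@H](CC(=O)O)OOC(C)(C)OC)C[C@H](C)/C=C\CCCCCCCc1ccccc1 | intermediate
16 | (3S,4S,8S,9Z)-3-hydroperoxy-4,8-dimethyl-6-methylidene-17-phenylheptadec-9-enoic acid | C=C(C[C@H](C)[C@H](CC(=O)O)OO)C[C@H](C)/C=C\CCCCCCCc1ccccc1 | intermediate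
17 | 2-[(3S,4S,6R)-4,6-dimethyl-6-[(2S,3Z)-2-methyl-11-phenylundec-3-en-1-yl]-1,2-dioxan-3-yl]acetic acid | C[C@H](/C=C\CCCCCCCc1ccccc1)C[C@]1(C)C[C@H](C)[C@H](CC(=O)O)OO1 | intermediate
18 | 2-[(3S,4S,6R)-4,6-dimethyl-6-[(2R)-2-methyl-11-phenylundecyl]-1,2-dioxan-3-yl]acetic acid | C[C@H](CCCCCCCCCc1ccccc1)C[C@]1(C)C[C@H](C)[C@H](CC(=O)O)OO1 | target

**Step count and risks**

Total steps: 10, including the two reagent preparations (steps 1 and 6). Longest linear sequence: 8 (steps 2, 3, 4, 5, 7, 8, 9, 10).

Steps most likely to fail: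

1. Step 9, the proposed new cyclisation. The risks are Hock-type or dehydrative decomposition of the secondary hydroperoxide under strong acid, cation capture by the C9=C10 alkene, and insufficient catalyst control at C6. The fallback uses known chemistry and sets out from 16. Cycloperoxymercuration with Hg(OAc)2 (CH2Cl2, cat. HClO4, 0 °C) closes the same 6-exo ring under substrate control to give 2-[(3S,4S,6R)-6-[(acetyloxymercurio)methyl]-4-methyl-6-[(2S,3Z)-2-methyl-11-phenylundec-3-en-1-yl]-1,2-dioxan-3-yl]acetic acid F1. Reductive demercuration (NaBH4, aq. NaOH, 0 °C) turns CH2Hg into the C6 methyl and, after chromatographic purification of the 6R isomer, comes back to the route at 17.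

2. Step 7, the peroxy-Michael addition. The γ-branched enal may react slowly, the enamine intermediate may collapse to an epoxy aldehyde, and 14 can revert by retro-Michael loss of the peroxide.

3. Step 4, the second α-allylation. Here the advanced allylsilane 7 is the limiting partner, the reverse of the usual stoichiometry, and its Z-alkene is exposed to CAN. The fallback sets out from 4 (with 3) and moves the difficult stoichiometry onto cheap material. Step 2 is run with excess propanal and oxidant so that 5 is allylated a second time in the same pot, giving C2-symmetric (2S,6S)-2,6-dimethyl-4-methylideneheptanedial F2, whose enantiopurity is raised because the minor enantiomer ends up largely as the meso isomer. Because the two aldehydes of F2 are homotopic, mono-Wittig reaction with one equivalent of ylide 6, added to excess F2 at −78 °C with recovery of unreacted dialdehyde, comes back to the route at 8.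

**Further compounds**
F1 | step 9 | 2-[(3S,4S,6R)-6-[(acetyloxymercurio)methyl]-4-methyl-6-[(2S,3Z)-2-methyl-11-phenylundec-3-en-1-yl]-1,2-dioxan-3-yl]acetic acid | C[C@H](/C=C\CCCCCCCc1ccccc1)C[C@]1(C[Hg]OC(C)=O)C[C@H](C)[C@H](CC(=O)O)OO1
F2 | step 4 | (2S,6S)-2,6-dimethyl-4-methylideneheptanedial | C=C(C[C@H](C)C=O)C[C@H](C)C=O
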